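**Plan**

- Retrosynthesis: the twelve O-methyl groups come off last. Ring B (rings lettered A to E from the phloroglucinol end) is cut at B-C3/B-C4, B-C5/B-C6 and B-C2/B-C3 into a 3,4-bis(aryloxy)cyclobutenone and methoxyacetylene. The cyclobutenone is cut at C1–C2 and C3–C4 into the aryloxyketene of the C-D-E fragment and the ring A aryl ethynyl ether; the C–O–D and D–O–E ether bonds go last.
- Enabling feature: ring B has aryloxy groups on adjacent carbons C1 and C2, a hydroxyl on C3 and a second oxygen on C5 meta to it, with C4 and C6 as CH. A vinylketene/alkoxyacetylene benzannulation gives exactly this resorcinol pattern, and both ether oxygens are already fixed on the four-membered ring.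
- Forward: rings E, D and C are joined by two Cu-catalysed etherifications; each activating formyl group is then turned into the next phenol by Baeyer–Villiger oxidation. The C-D-E phenol becomes an aryloxyacetyl chloride, its ketene adds to the ring A ynol ether, ring B is built last, and BBr3 frees the thirteen hydroxyls.
- Stereochemistry: the target is achiral; the one stereocentre on the way (C4 of the cyclobutenone) is racemic and is erased on aromatisation.

Key step: step 12

Assumption: compounds 1, 2, 6, 10, 15, 16 and 24 are taken as purchased; 23 and the transient species 29 and 31 are racemic, which has no consequence for the achiral target.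

Shorthand in names: "CDE-O" is the 3,5-dimethoxy-4-[3,4,5-trimethoxy-2-(3,4,5-trimethoxyphenoxy)phenoxy]phenoxy group; "TMP-O" is the 2,4,6-trimethoxyphenoxy group.

**Route**

Step 1
Reactants: 1 2-bromo-3,4,5-trimethoxybenzaldehyde; 2 3,4,5-trimethoxyphenol
Product: 3 3,4,5-trimethoxy-2-(3,4,5-trimethoxyphenoxy)benzaldehyde
Conditions: CuI (10 mol%), N,N-dimethylglycine (20 mol%), Cs2CO3, dioxane, 90 °C
Reagents that add atoms: none
Why: Ullmann diaryl ether coupling, in which the ortho formyl group activates the C–Br bond and the phenol partner has both ortho positions free.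

Step 2
Reactants: 3 3,4,5-trimethoxy-2-(3,4,5-trimethoxyphenoxy)benzaldehyde
Product: 5 3,4,5-trimethoxy-2-(3,4,5-trimethoxyphenoxy)phenol, via aryl formate 4 (not isolated)
Conditions: mCPBA, CH2Cl2, 0 °C to rt; then K2CO3, MeOH, rt
Reagents that add atoms: mCPBA, OOC(=O)c1cccc(Cl)c1
Why: Baeyer–Villiger (Dakin-type) oxidation, in which the electron-rich aryl group migrates in preference to hydrogen and the formate is methanolysed, so the formyl group that activated step 1 becomes the next phenol oxygen.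

Step 3
Reactants: 5 3,4,5-trimethoxy-2-(3,4,5-trimethoxyphenoxy)phenol; 6 4-bromo-3,5-dimethoxybenzaldehyde
Product: 7 3,5-dimethoxy-4-[3,4,5-trimethoxy-2-(3,4,5-trimethoxyphenoxy)phenoxy]benzaldehyde
Conditions: CuI (10 mol%), picolinic acid (20 mol%), K3PO4, DMSO, 100 °C
Reagents that add atoms: none
Why: Ullmann coupling under the CuI/picolinic acid conditions used for crowded diaryl ethers, helped by the para formyl group on the bromide that is flanked by two methoxy groups.

Step 4
Reactants: 7 3,5-dimethoxy-4-[3,4,5-trimethoxy-2-(3,4,5-trimethoxyphenoxy)phenoxy]benzaldehyde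
Product: 9 3,5-dimethoxy-4-[3,4,5-trimethoxy-2-(3,4,5-trimethoxyphenoxy)phenoxy]phenol (CDE-OH), via aryl formate 8 (not isolated)
Conditions: mCPBA, CH2Cl2, 0 °C to rt; then K2CO3, MeOH, rt
Reagents that add atoms: mCPBA, OOC(=O)c1cccc(Cl)c1
Why: Baeyer–Villiger oxidation with aryl migration favoured by the para aryloxy donor, as in the known conversion of 3,4,5-trimethoxybenzaldehyde into its phenol.

Step 5
Reactants: 9 CDE-OH; 10 ethyl bromoacetate
Product: 11 ethyl 2-(CDE-O)acetate
Conditions: K2CO3, acetone, reflux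
Reagents that add atoms: none
Why: Williamson ether synthesis of an unhindered phenoxide with a primary alpha-bromo ester.

Step 6
Reactants: 11 ethyl 2-(CDE-O)acetate
Product: 13 2-(CDE-O)acetic acid, via lithium carboxylate 12 (not isolated)
Conditions: LiOH, THF/H2O, rt; then 1 M HCl
Reagents that add atoms: lithium hydroxide, [Li+].[OH-]
Why: ester saponification, to which the methyl and diaryl ethers are inert.

Step 7
Reactants: 13 2-(CDE-O)acetic acid
Product: 14 2-(CDE-O)acetyl chloride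
Conditions: (COCl)2, DMF (cat.), CH2Cl2, 0 °C to rt; volatiles removed, used crude
Reagents that add atoms: oxalyl chloride, ClC(=O)C(Cl)=O
Why: acid chloride formation through the chloroiminium catalyst at low temperature and without Lewis acid, so Friedel–Crafts closure onto the electron-rich ring C should not compete.

Step 8
Reactants: 15 2,4,6-trimethoxyphenol; 16 trichloroethylene
Product: 18 2-[(E)-1,2-dichloroethenoxy]-1,3,5-trimethoxybenzene, via dichloroacetylene 17 (not isolated)
Conditions: K2CO3, DMF, 70 °C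
Reagents that add atoms: none
Why: base-induced dehydrochlorination of trichloroethylene followed by anti addition of the phenoxide to dichloroacetylene, the standard route to aryl (E)-1,2-dichlorovinyl ethers.

Step 9
Reactants: 18 2-[(E)-1,2-dichloroethenoxy]-1,3,5-trimethoxybenzene
Product: 21 2-(ethynyloxy)-1,3,5-trimethoxybenzene, via chloroethynyl ether 19 (not isolated), via lithium acetylide 20 (not isolated)
Conditions: n-BuLi (2.2 equiv), THF, −78 to −40 °C; then H2O, −78 °C; kept cold in solution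
Reagents that add atoms: none
Why: ynol ether synthesis by dehydrochlorination and lithium–chlorine exchange of a dichlorovinyl ether, with protonation of the acetylide giving the terminal aryl ethynyl ether that the two ortho methoxy groups shield.

Step 10
Reactants: 14 2-(CDE-O)acetyl chloride; 21 2-(ethynyloxy)-1,3,5-trimethoxybenzene
Product: 23 rac-4-(CDE-O)-3-(TMP-O)cyclobut-2-en-1-one, via aryloxyketene 22 (not isolated)
Conditions: Et3N (1.5 equiv), 21 (3 equiv), CH2Cl2, slow addition of 14, 0 °C to rt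
Reagents that add atoms: none
Why: ketene/ynol ether (2+2) cycloaddition, in which the nucleophilic CH terminus of 21 bonds to the ketene carbonyl carbon so that ring A oxygen lands on C3 and the C-D-E oxygen on C4; the new C4 stereocentre is formed racemic and needs no control.

Step 11
Reactants: 24 chloroacetaldehyde dimethyl acetal
Product: 27 methoxyacetylene, via 1-chloro-2-methoxyethene 25 (not isolated), via sodium methoxyacetylide 26 (not isolated)
Conditions: NaNH2 (3.2 equiv), liq. NH3, −33 °C; then cold brine, distilled into toluene at −78 °C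
Reagents that add atoms: none
Why: classical alkoxyacetylene preparation by twofold elimination (methanol, then HCl) with sodium amide, the acetylide being hydrolysed on quench.

Step 12
Reactants: 23 rac-4-(CDE-O)-3-(TMP-O)cyclobut-2-en-1-one; 27 methoxyacetylene
Product: 32 5-methoxy-2-(CDE-O)-3-(TMP-O)phenol, via vinylketene 28 (not isolated), via 4-vinylcyclobutenone 29 (not isolated), via dienylketene 30 (not isolated), via cyclohexadienone 31 (not isolated)
Conditions: 27 (5 equiv), toluene, sealed tube, 80 °C then 110 °C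
Reagents that add atoms: none
Why: Thermal 4π electrocyclic opening of 23, with the C4 aryloxy donor turning outward, should give vinylketene 28, whose carbonyl carbon is attacked by the CH terminus of 27 in a (2+2) cycloaddition to the 4-vinylcyclobutenone 29 (bonds B-C3/B-C4 and B-C5/B-C6); a second 4π opening gives dienylketene 30. Ring B, the only ring that persists, closes by thermal 6π electrocyclisation of 30 (bond B-C2/B-C3) to dienone 31, which tautomerises to phenol 32; the four-membered ring of 29 is transient. The closest known reaction type is the Danheiser benzannulation of a cyclobutenone with an alkoxyacetylene, which gives resorcinol monoethers. No stereocentre is created in 32, and the racemic centres of 23, 29 and 31 are erased on aromatisation. The selectivity needed is the regiochemistry of the ketene/ynol ether (2+2); the polarisation of 27 secures it by joining its oxygen-bearing carbon to the ketene alpha carbon, which puts the methoxy group at B-C5, meta to the new hydroxyl. Methoxyacetylene is chosen because it has no beta hydrogen and cannot fragment by retro-ene reaction on heating, and the excess should let capture of 28 outrun its self-reaction.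

Step 13
Reactants: 32 5-methoxy-2-(CDE-O)-3-(TMP-O)phenol
Product: 33 2-{2-[4-(3,4,5-trihydroxy-2-(3,4,5-trihydroxyphenoxy)phenoxy)-3,5-dihydroxyphenoxy]-3,5-dihydroxyphenoxy}benzene-1,3,5-triol (CNP0243665.0)
Conditions: BBr3 (excess), CH2Cl2, −78 °C to rt, argon; then H2O, 0 °C
Reagents that add atoms: none
Why: BBr3 cleavage of aryl methyl ethers by bromide attack at methyl of the boron-complexed ether; the diaryl ether bonds offer no such carbon and should survive, and the aryl borates are hydrolysed on quench.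

**Compound list**

1 | 2-bromo-3,4,5-trimethoxybenzaldehyde | O=Cc1cc(OC)c(OC)c(OC)c1Br | starting material
2 | 3,4,5-trimethoxyphenol | COc1cc(O)cc(OC)c1OC | starting material
3 | 3,4,5-trimethoxy-2-(3,4,5-trimethoxyphenoxy)benzaldehyde | O=Cc1cc(OC)c(OC)c(OC)c1Oc1cc(OC)c(OC)c(OC)c1 | intermediate
4 | 3,4,5-trimethoxy-2-(3,4,5-trimethoxyphenoxy)phenyl formate | O=COc1cc(OC)c(OC)c(OC)c1Oc1cc(OC)c(OC)c(OC)c1 | intermediate (not isolated)
5 | 3,4,5-trimethoxy-2-(3,4,5-trimethoxyphenoxy)phenol | Oc1cc(OC)c(OC)c(OC)c1Oc1cc(OC)c(OC)c(OC)c1 | intermediate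
6 | 4-bromo-3,5-dimethoxybenzaldehyde | O=Cc1cc(OC)c(Br)c(OC)c1 | starting material
7 | 3,5-dimethoxy-4-[3,4,5-trimethoxy-2-(3,4,5-trimethoxyphenoxy)phenoxy]benzaldehyde | O=Cc1cc(OC)c(Oc2cc(OC)c(OC)c(OC)c2Oc2cc(OC)c(OC)c(OC)c2)c(OC)c1 | intermediate
8 | 3,5-dimethoxy-4-[3,4,5-trimethoxy-2-(3,4,5-trimethoxyphenoxy)phenoxy]phenyl formate | O=COc1cc(OC)c(Oc2cc(OC)c(OC)c(OC)c2Oc2cc(OC)c(OC)c(OC)c2)c(OC)c1 | intermediate (not isolated)
9 | 3,5-dimethoxy-4-[3,4,5-trimethoxy-2-(3,4,5-trimethoxyphenoxy)phenoxy]phenol (CDE-OH) | Oc1cc(OC)c(Oc2cc(OC)c(OC)c(OC)c2Oc2cc(OC)c(OC)c(OC)c2)c(OC)c1 | intermediate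
10 | ethyl bromoacetate | CCOC(=O)CBr | starting material
11 | ethyl 2-(CDE-O)acetate | CCOC(=O)COc1cc(OC)c(Oc2cc(OC)c(OC)c(OC)c2Oc2cc(OC)c(OC)c(OC)c2)c(OC)c1 | intermediate
12 | lithium 2-(CDE-O)acetate | [Li+].[O-]C(=O)COc1cc(OC)c(Oc2cc(OC)c(OC)c(OC)c2Oc2cc(OC)c(OC)c(OC)c2)c(OC)c1 | intermediate (not isolated)
13 | 2-(CDE-O)acetic acid | OC(=O)COc1cc(OC)c(Oc2cc(OC)c(OC)c(OC)c2Oc2cc(OC)c(OC)c(OC)c2)c(OC)c1 | intermediate
14 | 2-(CDE-O)acetyl chloride | ClC(=O)COc1cc(OC)c(Oc2cc(OC)c(OC)c(OC)c2Oc2cc(OC)c(OC)c(OC)c2)c(OC)c1 | intermediate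
15 | 2,4,6-trimethoxyphenol | COc1cc(OC)c(O)c(OC)c1 | starting material
16 | trichloroethylene | ClC=C(Cl)Cl | starting material
17 | dichloroacetylene | ClC#CCl | intermediate (not isolated)
18 | 2-[(E)-1,2-dichloroethenoxy]-1,3,5-trimethoxybenzene | COc1cc(OC)c(O/C(Cl)=C\Cl)c(OC)c1 | intermediate
19 | 2-(chloroethynyloxy)-1,3,5-trimethoxybenzene | COc1cc(OC)c(OC#CCl)c(OC)c1 | intermediate (not isolated)
20 | lithium 2-(2,4,6-trimethoxyphenoxy)ethynide | [Li+].[C-]#COc1c(OC)cc(OC)cc1OC | intermediate (not isolated)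
21 | 2-(ethynyloxy)-1,3,5-trimethoxybenzene | COc1cc(OC)c(OC#C)c(OC)c1 | intermediate
22 | 2-(CDE-O)ethen-1-one (aryloxyketene) | O=C=COc1cc(OC)c(Oc2cc(OC)c(OC)c(OC)c2Oc2cc(OC)c(OC)c(OC)c2)c(OC)c1 | intermediate (not isolated)
23 | rac-4-(CDE-O)-3-(TMP-O)cyclobut-2-en-1-one | O=C1C=C(Oc2c(OC)cc(OC)cc2OC)C1Oc1cc(OC)c(Oc2cc(OC)c(OC)c(OC)c2Oc2cc(OC)c(OC)c(OC)c2)c(OC)c1 | intermediate
24 | chloroacetaldehyde dimethyl acetal | COC(CCl)OC | starting material
25 | 1-chloro-2-methoxyethene (E/Z mixture) | COC=CCl | intermediate (not isolated)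
26 | sodium methoxyacetylide | [Na+].[C-]#COC | intermediate (not isolated)
27 | methoxyacetylene | COC#C | intermediate
28 | (3Z)-4-(CDE-O)-3-(TMP-O)buta-1,3-dien-1-one (vinylketene) | O=C=C/C(Oc1c(OC)cc(OC)cc1OC)=C/Oc1cc(OC)c(Oc2cc(OC)c(OC)c(OC)c2Oc2cc(OC)c(OC)c(OC)c2)c(OC)c1 | intermediate (not isolated)
29 | rac-4-[(Z)-2-(CDE-O)-1-(TMP-O)ethenyl]-3-methoxycyclobut-2-en-1-one | O=C1C=C(OC)C1/C(Oc1c(OC)cc(OC)cc1OC)=C/Oc1cc(OC)c(Oc2cc(OC)c(OC)c(OC)c2Oc2cc(OC)c(OC)c(OC)c2)c(OC)c1 | intermediate (not isolated)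
30 | (3E,5Z)-6-(CDE-O)-3-methoxy-5-(TMP-O)hexa-1,3,5-trien-1-one (dienylketene) | O=C=C/C(OC)=C\C(Oc1c(OC)cc(OC)cc1OC)=C\Oc1cc(OC)c(Oc2cc(OC)c(OC)c(OC)c2Oc2cc(OC)c(OC)c(OC)c2)c(OC)c1 | intermediate (not isolated)
31 | rac-6-(CDE-O)-3-methoxy-5-(TMP-O)cyclohexa-2,4-dien-1-one | O=C1C=C(OC)C=C(Oc2c(OC)cc(OC)cc2OC)C1Oc1cc(OC)c(Oc2cc(OC)c(OC)c(OC)c2Oc2cc(OC)c(OC)c(OC)c2)c(OC)c1 | intermediate (not isolated)
32 | 5-methoxy-2-(CDE-O)-3-(TMP-O)phenol (dodecamethyl ether of the target, B-C3 hydroxyl free) | COc1cc(OC)c(Oc2cc(OC)cc(O)c2Oc2cc(OC)c(Oc3cc(OC)c(OC)c(OC)c3Oc3cc(OC)c(OC)c(OC)c3)c(OC)c2)c(OC)c1 | intermediate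
33 | 2-{2-[4-(3,4,5-trihydroxy-2-(3,4,5-trihydroxyphenoxy)phenoxy)-3,5-dihydroxyphenoxy]-3,5-dihydroxyphenoxy}benzene-1,3,5-triol | Oc1cc(O)c(Oc2cc(O)cc(O)c2Oc2cc(O)c(Oc3cc(O)c(O)c(O)c3Oc3cc(O)c(O)c(O)c3)c(O)c2)c(O)c1 | target

**Count**

Total step count: 13. Longest linear sequence: 10 steps (steps 1 to 7, then 10, 12 and 13).

**Steps most likely to fail**

Step 10. The aryloxyketene 22 may dimerise or oligomerise faster than the only moderately nucleophilic aryl ethynyl ether 21 captures it, and amine hydrochloride may add to the vinylogous aryl ester once it has formed. The fallback sets out from 14 and comes back at 33. The ketene from 14 and Et3N is trapped instead with commercial ethoxyacetylene, a much more nucleophilic ynol ether for which this (2+2) is routine, to give racemic 3-ethoxy-4-(CDE-O)cyclobut-2-en-1-one F1. Heating F1 with 27 runs the same benzannulation through the vinylketene F2, the 4-vinylcyclobutenone F3, the dienylketene F4 and the cyclohexadienone F5 (none isolated). It should give 3-ethoxy-5-methoxy-2-(CDE-O)phenol F6, whose free hydroxyl sits on the carbon that must carry ring A. Ullmann coupling of F6 with 2-bromo-1,3,5-trimethoxybenzene (CuI, picolinic acid, K3PO4, DMSO, 110 °C) should give the fully alkylated pentaaryl ether with an ethoxy group at B-C3 F7. BBr3 then cleaves its twelve methyl ethers and one ethyl ether to 33.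

Step 12. The cyclobutenone, stabilised as a vinylogous ester, may open only at temperatures where vinylketene 28 oligomerises or acylates the phenol being formed, so that capture by 27 loses out (aryl ester by-products can be returned to 32 with K2CO3/MeOH). The fallback sets out from 9 and comes back at 33, bringing ring B in as a ready-made arene. Ullmann coupling of 9 with 2-bromo-3,5-dimethoxybenzaldehyde (CuI, N,N-dimethylglycine, Cs2CO3, dioxane, 90 °C) gives 3,5-dimethoxy-2-(CDE-O)benzaldehyde F8. Baeyer–Villiger oxidation with mCPBA gives 3,5-dimethoxy-2-(CDE-O)phenyl formate F9, which K2CO3/MeOH converts into 3,5-dimethoxy-2-(CDE-O)phenol F10. Ullmann coupling of F10 with 2-bromo-1,3,5-trimethoxybenzene gives the tridecamethyl ether of the target F11, and BBr3 cleaves all thirteen methyl ethers to 33.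

Step 3. Oxidative addition and C–O bond formation at a bromide flanked by two methoxy groups may be so slow that 6 is reduced to the arene, or its aldehyde degraded by base, before coupling occurs. The fallback sets out from 5 and comes back at 7 by nucleophilic aromatic substitution without metal. The caesium phenoxide of 5 displaces fluoride from 4-fluoro-3,5-dimethoxybenzaldehyde (Cs2CO3, DMSO, 120 °C), the para formyl group stabilising the Meisenheimer adduct. The product is 7 itself, so no new compound arises.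

**Further compounds**

F1 | step 10 | rac-3-ethoxy-4-(CDE-O)cyclobut-2-en-1-one | O=C1C=C(OCC)C1Oc1cc(OC)c(Oc2cc(OC)c(OC)c(OC)c2Oc2cc(OC)c(OC)c(OC)c2)c(OC)c1
F2 | step 10 | (3Z)-3-ethoxy-4-(CDE-O)buta-1,3-dien-1-one | O=C=C/C(OCC)=C/Oc1cc(OC)c(Oc2cc(OC)c(OC)c(OC)c2Oc2cc(OC)c(OC)c(OC)c2)c(OC)c1
F3 | step 10 | rac-4-[(Z)-1-ethoxy-2-(CDE-O)ethenyl]-3-methoxycyclobut-2-en-1-one | O=C1C=C(OC)C1/C(OCC)=C/Oc1cc(OC)c(Oc2cc(OC)c(OC)c(OC)c2Oc2cc(OC)c(OC)c(OC)c2)c(OC)c1
F4 | step 10 | (3E,5Z)-5-ethoxy-3-methoxy-6-(CDE-O)hexa-1,3,5-trien-1-one | O=C=C/C(OC)=C\C(OCC)=C\Oc1cc(OC)c(Oc2cc(OC)c(OC)c(OC)c2Oc2cc(OC)c(OC)c(OC)c2)c(OC)c1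
F5 | step 10 | rac-5-ethoxy-3-methoxy-6-(CDE-O)cyclohexa-2,4-dien-1-one | O=C1C=C(OC)C=C(OCC)C1Oc1cc(OC)c(Oc2cc(OC)c(OC)c(OC)c2Oc2cc(OC)c(OC)c(OC)c2)c(OC)c1
F6 | step 10 | 3-ethoxy-5-methoxy-2-(CDE-O)phenol | Oc1cc(OC)cc(OCC)c1Oc1cc(OC)c(Oc2cc(OC)c(OC)c(OC)c2Oc2cc(OC)c(OC)c(OC)c2)c(OC)c1
F7 | step 10 | dodecamethyl B-C3-ethyl ether of the target | COc1cc(OC)c(Oc2cc(OC)cc(OCC)c2Oc2cc(OC)c(Oc3cc(OC)c(OC)c(OC)c3Oc3cc(OC)c(OC)c(OC)c3)c(OC)c2)c(OC)c1
F8 | step 12 | 3,5-dimethoxy-2-(CDE-O)benzaldehyde | O=Cc1cc(OC)cc(OC)c1Oc1cc(OC)c(Oc2cc(OC)c(OC)c(OC)c2Oc2cc(OC)c(OC)c(OC)c2)c(OC)c1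
F9 | step 12 | 3,5-dimethoxy-2-(CDE-O)phenyl formate | O=COc1cc(OC)cc(OC)c1Oc1cc(OC)c(Oc2cc(OC)c(OC)c(OC)c2Oc2cc(OC)c(OC)c(OC)c2)c(OC)c1
F10 | step 12 | 3,5-dimethoxy-2-(CDE-O)phenol | Oc1cc(OC)cc(OC)c1Oc1cc(OC)c(Oc2cc(OC)c(OC)c(OC)c2Oc2cc(OC)c(OC)c(OC)c2)c(OC)c1
F11 | step 12 | tridecamethyl ether of the target | COc1cc(OC)c(Oc2cc(OC)cc(OC)c2Oc2cc(OC)c(Oc3cc(OC)c(OC)c(OC)c3Oc3cc(OC)c(OC)c(OC)c3)c(OC)c2)c(OC)c1
F0 | step 3 | none | none
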